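(The data are calculated for an exercise.)

Elm has stopped. I wrote this note for whoever took over the bench; the charges, readings, options and questions come first.

common to all: substrate 0.040 M; free catalyst 4.6 mol%
- elm: solid reagent 2 equiv; temperature 50 °C; the very flask that is asked about, followed so far
- cedar: solid reagent 2 equiv; temperature 56 °C; run made earlier
- flask: solid reagent 2.00 equiv; temperature 50 °C; time 20 h

| run | time / h | product / % | substrate / % |
|---|---|---|---|
| elm | 2.00 | 12.8 | 87.0 |
| elm | 5.00 | 24.7 | 73.3 |
| elm | 10.0 | 31.5 | 65.2 |
| elm | 15.0 | 33.2 | 64.2 |
| elm | 20.0 | 33.4 | 63.2 |
| cedar | 2.00 | 12.0 | 86.1 |
| cedar | 5.00 | 20.1 | 77.2 |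
| cedar | 10.0 | 24.6 | 73.6 |
| cedar | 15.0 | 23.5 | 72.4 |
| cedar | 20.0 | 24.6 | 73.3 |

(standard deviation of a reading: 0.5 percentage points)

- west: change nothing and wait 6.0 h more
- south-west: at 20 h raise the temperature by 25 K, then wait 6.0 h
- south: at 20 h take out 90 % of the product then present, then wait 6.0 h
- east: at 20 h add free catalyst, 100 % of the amount charged, then wait 6.0 h

- as a solid, counted per litre of solution: solid reagent
- product that was removed still counts
- candidate steps: substrate + partner + free catalyst -> free catalyst + product; substrate + free catalyst -> spent catalyst A; solid reagent <-> partner; 2 free catalyst -> spent catalyst B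
- at the start none of the solid reagent is in solution
- additions bring no volume worth counting

- product, in percent of the substrate first charged, at 20 h
- which option adds most product ("none" when 2 percentage points or less is all one gets) (west / south-west / south / east / none)
- product present, with what was taken out counted in, in percent of the substrate first charged, after west
- product present, with what was taken out counted in, in percent of the substrate first charged, after east

The product reading of flask elm rose 0.2 percentage points over its last interval, less than the scatter of a reading, while substrate still read 63.2 %. So substrate was not what stopped it, and I took the catalyst to be dead. For 20.0 h I put down the last reading, 33.4 %, and I expected the same when the next person came.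

I froze one thing: I took partner as steady and assumed that a charge of catalyst takes away a fixed fraction of what it finds, in the manner of a pseudo-first-order step, and not a fixed amount. For elm that gives 0.406, which I called the reach R, the natural logarithm of the share of substrate not yet product before a catalyst charge over the share not yet product after it. Cedar, at 56 °C, reached 0.282, less than elm, so I wrote: do not heat. Do not wait either, and leave the product in; neither run had any taken out.

Add catalyst. A second equal charge with the same R gives 55.6 %. I held that as a low guess: the first charge began with none of the solid reagent in solution, and a new one would not.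

The forecast gave 33.5 % now, 33.7 % after west and, as a central figure where I held mine low, 55.5 % after east, and chose east: “Fresh catalyst restarts the reaction, with partner already dissolved”.

The flask gave 33.7 % now, 33.8 % after west and 77.0 % after east, a gain of 43 points.

    substrate + partner + free catalyst → free catalyst + product (k = 620 M⁻² min⁻¹, Ea = 46.0 kJ mol⁻¹)
    substrate + free catalyst → spent catalyst A (k = 0.190 M⁻¹ min⁻¹, Ea = 60.0 kJ mol⁻¹)
    solid reagent ⇌ partner, rate k3*(cs3 - [partner]) while solid is left; crystals form when [partner] > cs3 (solubility = 16.0 mM, k = 0.00620 min⁻¹)
    2 free catalyst → spent catalyst B (k = 3.70 M⁻¹ min⁻¹, Ea = 55.0 kJ mol⁻¹)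
    (constants at 50 °C)

The second charge had a reach of 1.06, larger than my frozen R. In this flask the product step gave substrate a half-life of 13 h at 3.29 h, but 51 d at 20.0 h, with free catalyst at 0.0523 % of its charge. The same recipe at 0.010 M of substrate stood at 60.2 % of product, a reach of 0.922.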